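The route rests on cutting the ketone carbon from C8 of the 2H-chromene, and it exploits the fact that C8 is ortho to the pyran oxygen O1 on C8a. The 2-prenyl-3,5-dioxygenated benzoic acid is first hung on that oxygen as the aryl ester of symmetrical 3,5-bis(methoxymethoxy)phenol. A photo-Fries rearrangement then moves the aroyl group from O1 to the neighbouring ring carbon: in one operation it forms the diaryl ketone at the final oxidation level and releases O1–H as the only free phenol. That phenol, flanked by the ketone-bearing carbon and one open position (the future C4a), forces a regiospecific pyran annulation with prenal before the four MOM ethers are removed.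

Key step: step 7

Remark: the target has no stereocentre and no stereogenic double bond, so no stereocontrol is needed; stannane 6 is taken as a purchasable reagent.

Step 1
Reactants: 1 phloroglucinol
Product: 2 3,5-bis(methoxymethoxy)phenol
Conditions: MOMCl (2.0 equiv), i-Pr2NEt, DMF, 0 °C to rt; chromatography
Reagents that add atoms: chloromethyl methyl ether, COCCl
Why: Williamson-type O-alkylation with an α-chloro ether, run statistically; because the three hydroxyls of phloroglucinol are equivalent the bis-ether is a single isomer, to be separated from mono- and tris-ether.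

Step 2
Reactants: 3 methyl 3,5-dihydroxybenzoate
Product: 4 methyl 3,5-bis(methoxymethoxy)benzoate
Conditions: MOMCl (2.5 equiv), i-Pr2NEt, CH2Cl2, 0 °C to rt
Reagents that add atoms: chloromethyl methyl ether, COCCl
Why: Williamson-type acetal protection of both equivalent phenols under amine base, which leaves the methyl ester untouched.

Step 3
Reactants: 4 methyl 3,5-bis(methoxymethoxy)benzoate
Product: 5 methyl 2-bromo-3,5-bis(methoxymethoxy)benzoate
Conditions: NBS (1.05 equiv), MeCN, 0 °C to rt, dark
Reagents that add atoms: N-bromosuccinimide, O=C1CCC(=O)N1Br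
Why: electrophilic aromatic bromination at C2, which is para to one MOM ether and ortho to the other and less hindered than C4 between the two ethers, as is usual for 3,5-dialkoxybenzoates.

Step 4
Reactants: 5 methyl 2-bromo-3,5-bis(methoxymethoxy)benzoate; 6 tributyl(3-methylbut-2-en-1-yl)stannane
Product: 7 methyl 3,5-bis(methoxymethoxy)-2-(3-methylbut-2-en-1-yl)benzoate
Conditions: Pd(PPh3)4 (5 mol %), DMF, 100 °C
Reagents that add atoms: none
Why: Stille cross-coupling of an aryl bromide with an allylic stannane, in which reductive elimination from the less substituted allyl terminus should give the linear prenyl arene.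

Step 5
Reactants: 7 methyl 3,5-bis(methoxymethoxy)-2-(3-methylbut-2-en-1-yl)benzoate
Product: 8 3,5-bis(methoxymethoxy)-2-(3-methylbut-2-en-1-yl)benzoic acid
Conditions: LiOH·H2O, THF–MeOH–H2O, 50 °C; then 1 M HCl to pH 4, 0 °C
Reagents that add atoms: lithium hydroxide, [Li+].[OH-]
Why: ester saponification (acyl–oxygen cleavage), to which MOM acetals and the alkene are inert; brief cold acidification to pH 4 should spare the acetals.

Step 6
Reactants: 8 3,5-bis(methoxymethoxy)-2-(3-methylbut-2-en-1-yl)benzoic acid; 2 3,5-bis(methoxymethoxy)phenol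
Product: 9 3,5-bis(methoxymethoxy)phenyl 3,5-bis(methoxymethoxy)-2-(3-methylbut-2-en-1-yl)benzoate
Conditions: DIC, DMAP (cat.), CH2Cl2, 0 °C to rt
Reagents that add atoms: none
Why: Steglich esterification through the O-acylisourea and acylpyridinium, a neutral method suited to the acid-labile MOM groups and to an unhindered phenol.

Step 7
Reactants: 9 3,5-bis(methoxymethoxy)phenyl 3,5-bis(methoxymethoxy)-2-(3-methylbut-2-en-1-yl)benzoate
Product: 11 [2-hydroxy-4,6-bis(methoxymethoxy)phenyl][3,5-bis(methoxymethoxy)-2-(3-methylbut-2-en-1-yl)phenyl]methanone, via ortho-acyl cyclohexadienone 10 (not isolated)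
Conditions: hν (254 nm, quartz), argon-purged MeCN (5 mM), rt
Reagents that add atoms: none
Why: Excitation of the aryl ester leads to homolysis of the O1–C(=O) bond from the singlet state; the 3,5-bis(methoxymethoxy)phenoxyl and aroyl radicals recombine inside the solvent cage at the ring carbon ortho to oxygen to give dienone 10, which enolises to the hydrogen-bonded o-hydroxy ketone 11, so the ketone-carbon-to-aryl-carbon bond of the target is made here. The closest known reaction type is the photo-Fries rearrangement of aryl benzoates to 2-hydroxybenzophenones. No ring is closed and no stereocentre survives, since the sp3 carbon of 10 is erased on tautomerisation. The step needs ortho over para recombination and recombination over cage escape: the two ortho carbons lie next to the broken bond and are equivalent by the symmetry of the phenol ring, so only one ortho product can form, whereas the para carbon is remote and flanked by two MOM ethers. The neutral, room-temperature conditions leave the MOM acetals and the prenyl group untouched, and the chelated o-hydroxybenzophenone product should be shielded from further photoreaction by rapid excited-state proton transfer.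

Step 8
Reactants: 11 [2-hydroxy-4,6-bis(methoxymethoxy)phenyl][3,5-bis(methoxymethoxy)-2-(3-methylbut-2-en-1-yl)phenyl]methanone; 12 3-methylbut-2-enal
Product: 14 [5,7-bis(methoxymethoxy)-2,2-dimethyl-2H-chromen-8-yl][3,5-bis(methoxymethoxy)-2-(3-methylbut-2-en-1-yl)phenyl]methanone, via o-quinone methide 13 (not isolated)
Conditions: ethylenediammonium diacetate (20 mol %), xylene, 140 °C
Reagents that add atoms: none
Why: amine-catalysed Knoevenagel-type condensation at the only open ortho carbon of the single free phenol gives o-quinone methide 13, which closes by oxa-6π electrocyclisation (formal [3+3] chromene annulation); the other ortho carbon carries the ketone, so only the 8-aroyl chromene can form.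

Step 9
Reactants: 14 [5,7-bis(methoxymethoxy)-2,2-dimethyl-2H-chromen-8-yl][3,5-bis(methoxymethoxy)-2-(3-methylbut-2-en-1-yl)phenyl]methanone
Product: 15 [5,7-dihydroxy-2,2-dimethyl-2H-chromen-8-yl][3,5-dihydroxy-2-(3-methylbut-2-en-1-yl)phenyl]methanone (CNP0076744.0)
Conditions: HCl (1.25 M in MeOH), argon, rt to 40 °C
Reagents that add atoms: none
Why: acid-catalysed transacetalisation of the four aryl MOM ethers to dimethoxymethane frees the phenols, with dilute acid and low temperature chosen to spare the o-prenylphenol and the chromene alkene.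

Compound list
1 | phloroglucinol (benzene-1,3,5-triol) | Oc1cc(O)cc(O)c1 | starting material
2 | 3,5-bis(methoxymethoxy)phenol | COCOc1cc(O)cc(OCOC)c1 | intermediate
3 | methyl 3,5-dihydroxybenzoate | COC(=O)c1cc(O)cc(O)c1 | starting material
4 | methyl 3,5-bis(methoxymethoxy)benzoate | COC(=O)c1cc(OCOC)cc(OCOC)c1 | intermediate
5 | methyl 2-bromo-3,5-bis(methoxymethoxy)benzoate | COC(=O)c1cc(OCOC)cc(OCOC)c1Br | intermediate
6 | tributyl(3-methylbut-2-en-1-yl)stannane | CCCC[Sn](CCCC)(CCCC)CC=C(C)C | starting material
7 | methyl 3,5-bis(methoxymethoxy)-2-(3-methylbut-2-en-1-yl)benzoate | COC(=O)c1cc(OCOC)cc(OCOC)c1CC=C(C)C | intermediate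
8 | 3,5-bis(methoxymethoxy)-2-(3-methylbut-2-en-1-yl)benzoic acid | OC(=O)c1cc(OCOC)cc(OCOC)c1CC=C(C)C | intermediate
9 | 3,5-bis(methoxymethoxy)phenyl 3,5-bis(methoxymethoxy)-2-(3-methylbut-2-en-1-yl)benzoate | CC(C)=CCc1c(OCOC)cc(OCOC)cc1C(=O)Oc1cc(OCOC)cc(OCOC)c1 | intermediate
10 | 6-[3,5-bis(methoxymethoxy)-2-(3-methylbut-2-en-1-yl)benzoyl]-3,5-bis(methoxymethoxy)cyclohexa-2,4-dien-1-one (transient, racemic at C6) | CC(C)=CCc1c(OCOC)cc(OCOC)cc1C(=O)C1C(=O)C=C(OCOC)C=C1OCOC | intermediate
11 | [2-hydroxy-4,6-bis(methoxymethoxy)phenyl][3,5-bis(methoxymethoxy)-2-(3-methylbut-2-en-1-yl)phenyl]methanone | CC(C)=CCc1c(OCOC)cc(OCOC)cc1C(=O)c1c(O)cc(OCOC)cc1OCOC | intermediate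
12 | 3-methylbut-2-enal (prenal) | CC(C)=CC=O | starting material
13 | 2-[3,5-bis(methoxymethoxy)-2-(3-methylbut-2-en-1-yl)benzoyl]-3,5-bis(methoxymethoxy)-6-(3-methylbut-2-en-1-ylidene)cyclohexa-2,4-dien-1-one (o-quinone methide, transient) | O=C1C(=CC=C(C)C)C(OCOC)=CC(OCOC)=C1C(=O)c1cc(OCOC)cc(OCOC)c1CC=C(C)C | intermediate
14 | [5,7-bis(methoxymethoxy)-2,2-dimethyl-2H-chromen-8-yl][3,5-bis(methoxymethoxy)-2-(3-methylbut-2-en-1-yl)phenyl]methanone | CC(C)=CCc1c(OCOC)cc(OCOC)cc1C(=O)c1c(OCOC)cc(OCOC)c2c1OC(C)(C)C=C2 | intermediate
15 | [5,7-dihydroxy-2,2-dimethyl-2H-chromen-8-yl][3,5-dihydroxy-2-(3-methylbut-2-en-1-yl)phenyl]methanone | CC(C)=CCc1c(O)cc(O)cc1C(=O)c1c(O)cc(O)c2c1OC(C)(C)C=C2 | target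

Total step count: 9
Longest linear sequence: 8 steps (3 → 4 → 5 → 7 → 8 → 9 → 11 → 14 → 15); step 1 supplies phenol 2 for step 6.

Steps most likely to fail

Step 7 (photo-Fries rearrangement). The caged radical pair may recombine at the para carbon or escape the cage (loss to phenol and aldehyde). The absorbing product may also stall conversion, and the prenyl alkene may enter side photochemistry. The fallback uses organolithium chemistry, sets out from ester 7 and phloroglucinol 1, and comes back at compound 11. Ester 7 is reduced with DIBAL-H (CH2Cl2, −78 to 0 °C) to benzylic alcohol F1, which MnO2 (CH2Cl2, rt) oxidises to aldehyde F2. Phloroglucinol 1 is exhaustively protected (NaH, MOMCl, DMF) to 1,3,5-tris(methoxymethoxy)benzene F3. n-BuLi (THF, 0 °C) lithiates F3 between two MOM ethers (all three ring CH are equivalent) to give aryllithium F4, which adds to F2 at −78 °C to give racemic diarylmethanol F5. MnO2 oxidation then gives ketone F6. MgBr2·OEt2 (Et2O–CH2Cl2, rt), chelated between the ketone oxygen and one flanking MOM ether, should cleave that one ether only and deliver 11.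

Step 8 (chromene annulation). The hydrogen-bonded phenol may be too weak a nucleophile, so that condensation at the ring carbon is outrun by self-condensation of the enal. The fallback sets out from 11 and comes back at 14. Phenol 11 is O-alkylated with 3-chloro-3-methylbut-1-yne (K2CO3, KI, CuI cat., DMF, 60 °C) to 1,1-dimethylpropargyl ether F7. Heating (N,N-diethylaniline, 150 °C) should then bring about aromatic propargyl Claisen rearrangement to the single open ortho carbon, enolisation, 1,5-hydrogen shift and oxa-6π closure to 14.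

Step 9 (global MOM removal). Under protic acid the prenyl chain may cyclise onto the neighbouring A-ring hydroxyl (chroman formation), and the electron-rich chromene alkene may add methanol or oligomerise before all four acetals are gone. The fallback sets out from 14 and comes back at 15 without Brønsted acid. TMSOTf/2,2′-bipyridyl (MeCN, 0 °C to rt) should transfer the methoxymethyl groups to the pyridine base and convert each aryl MOM ether into a trimethylsilyl ether, giving tetrakis(trimethylsilyl) ether F8. Addition of water then hydrolyses the silyl ethers under essentially neutral conditions to 15.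

Further compounds
F1 | step 7 | [3,5-bis(methoxymethoxy)-2-(3-methylbut-2-en-1-yl)phenyl]methanol | OCc1cc(OCOC)cc(OCOC)c1CC=C(C)C
F2 | step 7 | 3,5-bis(methoxymethoxy)-2-(3-methylbut-2-en-1-yl)benzaldehyde | O=Cc1cc(OCOC)cc(OCOC)c1CC=C(C)C
F3 | step 7 | 1,3,5-tris(methoxymethoxy)benzene | COCOc1cc(OCOC)cc(OCOC)c1
F4 | step 7 | [2,4,6-tris(methoxymethoxy)phenyl]lithium | [Li]c1c(OCOC)cc(OCOC)cc1OCOC
F5 | step 7 | [3,5-bis(methoxymethoxy)-2-(3-methylbut-2-en-1-yl)phenyl][2,4,6-tris(methoxymethoxy)phenyl]methanol (racemic) | CC(C)=CCc1c(OCOC)cc(OCOC)cc1C(O)c1c(OCOC)cc(OCOC)cc1OCOC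
F6 | step 7 | [3,5-bis(methoxymethoxy)-2-(3-methylbut-2-en-1-yl)phenyl][2,4,6-tris(methoxymethoxy)phenyl]methanone | CC(C)=CCc1c(OCOC)cc(OCOC)cc1C(=O)c1c(OCOC)cc(OCOC)cc1OCOC
F7 | step 8 | [3,5-bis(methoxymethoxy)-2-(3-methylbut-2-en-1-yl)phenyl][2,4-bis(methoxymethoxy)-6-(2-methylbut-3-yn-2-yloxy)phenyl]methanone | CC(C)=CCc1c(OCOC)cc(OCOC)cc1C(=O)c1c(OC(C)(C)C#C)cc(OCOC)cc1OCOC
F8 | step 9 | [2,2-dimethyl-5,7-bis(trimethylsilyloxy)-2H-chromen-8-yl][2-(3-methylbut-2-en-1-yl)-3,5-bis(trimethylsilyloxy)phenyl]methanone | CC(C)=CCc1c(O[Si](C)(C)C)cc(O[Si](C)(C)C)cc1C(=O)c1c(O[Si](C)(C)C)cc(O[Si](C)(C)C)c2c1OC(C)(C)C=C2
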